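Cedar, charged with X at 0.15 M, reads L at 5.4% after 0.833 d, 14.6% after 2.00 d and 13.4% after 5.00 d, so L in cedar turns over within the time allowed, long after its feed of J has ended.

| setting | oak | cedar | flask |
|---|---|---|---|
| X | 0.10 M | 0.15 M | 0.10 M |
| J | 0.40 M (fed, over 12 h) | 0.40 M (fed, over 12 h) | 0.400 M (fed, over 12 h) |
| remark | the very flask that is asked about, followed so far | run made earlier |  |
| time |  |  | 5.0 d |

- oak (time / h: L / %): 2.00: 0.2; 5.00: 0; 10.0: 1.3; 15.0: 3.5
- cedar (time / d: L / %): 0.417: 0.7; 0.833: 5.4; 2.00: 14.6; 5.00: 13.4

(standard deviation of a reading: 0.3 percentage points)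

* when, up to 5.0 d, the flask holds most L
* the amount of L, in percent of the X charged, at that time



Turned round, the question is whether such a turn could come from a shortage of J. A bis adduct holds two J for each L, so that is the least J an L can cost, and in a ratio of J charged to J so needed time drops out, which lets the charges give a first answer. Call cover the whole charge cJ over the J that two additions to the charged cX take: 2.00 in oak, which is this flask followed so far, and 1.33 in cedar. A cover below one means a charge of J too small for two additions to every X. Oak stands above that, and further above it than cedar, so X is the limiting reagent for L in both, and the sag in cedar points to a loss of L. The reckoning made here takes the highest L in proportion to cover: the cedar reading at 2.00 d times the ratio of covers gives 21.9%, with the maximum between 2.00 d and 5.00 d.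

The forecast is lower, with 18.5% (16.5% to 21%) at 2.8 d (2 d to 3.8 d), on the ground that “Oak has more spare J than cedar”.

The flask gives 19.9% at 3.46 d, inside that bracket and 2 percentage points below the proportion.

    J + Q → L + E (k = 2.40 × 10⁻⁵ L mol⁻¹ s⁻¹)
    J + L ⇌ Z + E (K = 0.720, k = 8.70 × 10⁻⁵ L mol⁻¹ s⁻¹)
    X + J → Q + E (k = 3.40 × 10⁻⁵ L mol⁻¹ s⁻¹)
    L + E → G (k = 5.10 × 10⁻⁵ L mol⁻¹ s⁻¹)

At 5.00 d the flask keeps 51% of its J, while the neighbour with X at 0.25 M, cover 0.800, keeps 14% and reaches 11.9% of L, less than this flask. Of the flask's turnover up to 5.0 d, half of X + J into Q + E is done by 0.872 d, earlier than half of L + E into G, done by 3.31 d. At 3.46 d, the best time, G stands at 24.1% beside L at 19.9%, and at 5.00 d G reaches 44.1%.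

The numbers in the tables are calculated for an exercise; noise was put on by code.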